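**Retrosynthetic overview**
1. Guanine last: the C8–aryl bond comes from a Traube annulation of 2,5,6-triaminopyrimidin-4(3H)-one on a salicylaldehyde, itself made by ortho-formylation of the ring A phenol at its only free ortho position (late C–H functionalisation of the bare cyclophane).
2. Key disconnection: the C2–CH2(ring A) bond of the 14-membered ring together with C3=N4 of the piperazine, in one telescoped cascade: amine–aldehyde condensation to a cyclic imine, 1,6-addition of its enamine carbon C2 to a ring A para-quinone methide, reduction of C3=N4.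
3. Enabling feature: in ring A the hydroxyl is para to the benzylic carbon, so that carbon can be unmasked as the exocyclic CH2 of a para-quinone methide; C2 is α to C3 and β to N4, so it is the nucleophilic carbon of the N4–C3 imine/enamine; the short diaryl ether bridge forces C2 cis to C5.
4. Acyclic precursor from N-Boc-4-borono-L-phenylalanine (C5, ring B), 3,4-dihydroxybenzaldehyde (ring A) and aminoacetaldehyde dimethyl acetal (N1, C2, C3) by Chan–Lam ether coupling and reductive amination.
5. Ring order: rings A and B and the pyrimidinone are purchased; the piperazine ring and the 14-membered ring form together in the key step; the imidazole ring of the guanine closes last.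

Key step: step 8

Remark: piperazine locants used throughout are N1, C2 (carries the ring A benzylic carbon), C3, N4, C5 (carries the ring B benzylic carbon, from L-phenylalanine), C6; ring A is the phenol ring, ring B the para-phenylene ring; the target is (2S,5S), i.e. cis.

**Step 1**
Reactants: 1 3,4-dihydroxybenzaldehyde
Product: 2 3-hydroxy-4-[(4-methoxybenzyl)oxy]benzaldehyde
Conditions: 4-methoxybenzyl chloride, NaHCO3, NaI (cat.), DMF, 40 °C
Reagents that add atoms: 4-methoxybenzyl chloride, COc1ccc(CCl)cc1
Why: Regioselective Williamson etherification: the 4-hydroxyl, para to the formyl group, is the more acidic one and is alkylated under weak base, leaving the 3-hydroxyl free for the ether coupling.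

**Step 2**
Reactants: 3 N-Boc-4-borono-L-phenylalanine
Product: 4 Weinreb amide of 3, tert-butyl (S)-{3-(4-boronophenyl)-1-[methoxy(methyl)amino]-1-oxopropan-2-yl}carbamate
Conditions: MeNHOMe·HCl, EDC·HCl, HOBt, N-methylmorpholine, CH2Cl2, 0 °C to rt
Reagents that add atoms: N,O-dimethylhydroxylamine hydrochloride, CNOC.Cl
Why: Carbodiimide amide coupling gives the Weinreb amide, which later stops at the aldehyde level and resists α-epimerisation better than an ester; the boronic acid is inert to EDC/HOBt.

**Step 3**
Reactants: 2 3-hydroxy-4-[(4-methoxybenzyl)oxy]benzaldehyde; 4 Weinreb amide boronic acid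
Product: 5 diaryl ether aldehyde, the (S)-Weinreb amide of 4 in which boron is replaced by the 5-formyl-2-[(4-methoxybenzyl)oxy]phenoxy group
Conditions: Cu(OAc)2, pyridine, 4 Å molecular sieves, CH2Cl2, air, rt
Reagents that add atoms: none
Why: Chan–Lam–Evans oxidative coupling of a phenol with an arylboronic acid should form the diaryl ether at room temperature without touching the α-stereocentre, the aldehyde or the PMB ether.

**Step 4**
Reactants: 5 diaryl ether aldehyde
Product: 6 benzylic alcohol (CH2OH in place of CHO of 5)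
Conditions: NaBH4, THF/MeOH, 0 °C
Reagents that add atoms: none
Why: Borohydride reduction is chemoselective for the aryl aldehyde; Weinreb amide and carbamate are inert at 0 °C.

**Step 5**
Reactants: 6 benzylic alcohol
Product: 8 benzylic p-tolyl sulfone (CH2SO2C6H4CH3 in place of CH2OH of 6), via benzylic chloride 7 (not isolated)
Conditions: MsCl, Et3N, CH2Cl2, 0 °C; then sodium p-toluenesulfinate, Bu4NI (cat.), DMF, 50 °C
Reagents that add atoms: sodium p-toluenesulfinate, Cc1ccc(cc1)S(=O)[O-].[Na+]; methanesulfonyl chloride, CS(=O)(=O)Cl (supplies the chlorine of 7 only)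
Why: Mesylation of a para-alkoxybenzylic alcohol collapses to the chloride, and sulfinate S-alkylation (nucleophilic substitution) then gives an acid-stable sulfone that will serve as the leaving group for quinone methide release.

**Step 6**
Reactants: 8 benzylic sulfone Weinreb amide
Product: 9 N-Boc α-amino aldehyde, tert-butyl (S)-{1-oxo-3-[4-(2-[(4-methoxybenzyl)oxy]-5-(tosylmethyl)phenoxy)phenyl]propan-2-yl}carbamate
Conditions: LiAlH4, THF, −40 to 0 °C; aq. KHSO4; used at once
Reagents that add atoms: none
Why: Weinreb amide reduction stops at the chelated tetrahedral intermediate and should release the aldehyde on work-up without over-reduction; the sulfone and PMB ether are not reduced under these conditions.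

**Step 7**
Reactants: 9 N-Boc α-amino aldehyde; 10 aminoacetaldehyde dimethyl acetal
Product: 12 cascade precursor: N4-Boc diamine with N1 carrying Cbz plus the CH2CH(OCH3)2 arm, via secondary amine 11 (not isolated)
Conditions: NaBH(OAc)3, AcOH, ClCH2CH2Cl, 0 °C to rt; then sat. aq. NaHCO3, CbzCl, rt
Reagents that add atoms: benzyl chloroformate, O=C(Cl)OCc1ccccc1
Why: Reductive amination followed by Schotten–Baumann acylation installs the C6–N1 bond and the N1 carbamate; the C5 stereocentre is not touched provided the aldehyde is not stored.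

**Step 8**
Reactants: 12 cascade precursor
Product: 16 N1-Cbz macrocyclic piperazine (2S,5S) with free N4–H plus free ring A phenol, via cyclic imine 13 (not isolated), via quinone methide enamine 14 (not isolated), via macrocyclic imine 15 (not isolated)
Conditions: TFA/CH2Cl2/H2O (10:10:1), pentamethylbenzene, 0 °C to rt, evaporate; then slow addition to Cs2CO3, MeCN (1 mM), 50 °C, Ar; then NaBH4, MeOH, 0 °C
Reagents that add atoms: none
Why: Proposed new method: TFA removes Boc and PMB and hydrolyses the acetal, so N4 condenses with the C3 aldehyde (6-exo-trig addition, then dehydration) to the six-membered cyclic imine 13, whose enamine tautomer N4H–C3=C2 makes C2 nucleophilic; on neutralisation the ring A phenoxide expels p-toluenesulfinate to give the para-quinone methide 14, C2 adds to its exocyclic CH2 in an intramolecular 1,6-conjugate addition that closes the 14-membered ring (endo at the quinone methide C=CH2, high dilution), and NaBH4 then reduces C3=N4 of 15. The closest known reaction types are the enamine 1,6-addition of aldehydes to para-quinone methides in aminocatalysis, the base-induced release of quinone methides from hydroxybenzyl sulfones, and the interception of a reductive amination at its enamine stage; their union in a ring-forming cascade on a 2-amino aldimine is new. Re-aromatisation of ring A should make the C–C bond formation irreversible and pay for the strain of the cyclophane. The new stereocentre C2 is controlled by the tether: the ten-atom bridge C5–CH2–ring B–O–ring A–CH2, with its rigid para- and meta-phenylene units, can span C2 and C5 only on one face of the six-membered ring (cis, bicyclo[10.2.2]), so 5S dictates 2S, and any equilibration of the α-imino centre in 15 can only return the same isomer. The step needs C- over N- and O-alkylation and ring closure over oligomerisation: C2 is the only enamine carbon, N1 is a carbamate, attack by N4 would require a 12-membered ansa ring and is reversible, and reversible return of sulfinate should keep the quinone methide at a low stationary concentration.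

**Step 9**
Reactants: 16 N1-Cbz macrocyclic piperazine
Product: 17 N1,N4-bis-Cbz macrocyclic piperazine, ring A phenol free
Conditions: N-(benzyloxycarbonyloxy)succinimide, Et3N, CH2Cl2, 0 °C to rt
Reagents that add atoms: N-(benzyloxycarbonyloxy)succinimide, O=C(OCc1ccccc1)ON1C(=O)CCC1=O
Why: Chemoselective N-acylation (carbamate formation) of the secondary amine N4 by the succinimidyl carbonate leaves the phenol free and removes the amine that would otherwise undergo Mannich chemistry with formaldehyde in step 10.

**Step 10**
Reactants: 17 N1,N4-bis-Cbz macrocyclic piperazine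
Product: 19 salicylaldehyde (CHO at the ring A carbon ortho to OH), via salicyl alcohol 18 (not isolated)
Conditions: MgCl2, Et3N, paraformaldehyde, MeCN, reflux
Reagents that add atoms: paraformaldehyde (as formaldehyde), C=O
Why: Magnesium-phenoxide-directed ortho-formylation (Casnati–Skattebøl) delivers formaldehyde only to the free position ortho to the ring A hydroxyl, since the other ortho position carries the aryloxy group and the para position the benzylic carbon; ring B is not a phenol and should not react.

**Step 11**
Reactants: 19 salicylaldehyde; 20 2,5,6-triaminopyrimidin-4(3H)-one sulfate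
Product: 22 N1,N4-bis-Cbz guanipiperazine A, via Schiff base 21 (not isolated)
Conditions: NaOAc, DMSO, 110 °C, open to air
Reagents that add atoms: none
Why: Traube-type purine annulation: the 5-amino group condenses with the aldehyde, the 6-amino group adds to the imine, and aerobic dehydrogenation of the dihydropurine should give the 8-arylguanine.

**Step 12**
Reactants: 22 N1,N4-bis-Cbz guanipiperazine A
Product: 23 guanipiperazine A
Conditions: H2 (1 atm), Pd(OH)2/C, MeOH/AcOH, rt; then aq. NH3 to the free base
Reagents that add atoms: none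
Why: Hydrogenolysis of both benzyl carbamates liberates N1 and N4; the diaryl ether, phenol and guanine are inert and the skeleton holds no benzylic C–N or C–O bond.

**Compound list**
1 | 3,4-dihydroxybenzaldehyde | O=Cc1ccc(O)c(O)c1 | starting material
2 | 3-hydroxy-4-[(4-methoxybenzyl)oxy]benzaldehyde | O=Cc1ccc(OCc2ccc(OC)cc2)c(O)c1 | intermediate
3 | N-Boc-4-borono-L-phenylalanine | CC(C)(C)OC(=O)N[C@@H](Cc1ccc(cc1)B(O)O)C(=O)O | starting material
4 | tert-butyl (S)-{3-(4-boronophenyl)-1-[methoxy(methyl)amino]-1-oxopropan-2-yl}carbamate | CC(C)(C)OC(=O)N[C@@H](Cc1ccc(cc1)B(O)O)C(=O)N(C)OC | intermediate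
5 | (S)-diaryl ether aldehyde Weinreb amide | CC(C)(C)OC(=O)N[C@@H](Cc1ccc(cc1)Oc1cc(C=O)ccc1OCc1ccc(OC)cc1)C(=O)N(C)OC | intermediate
6 | (S)-benzylic alcohol Weinreb amide | CC(C)(C)OC(=O)N[C@@H](Cc1ccc(cc1)Oc1cc(CO)ccc1OCc1ccc(OC)cc1)C(=O)N(C)OC | intermediate
7 | (S)-benzylic chloride Weinreb amide | CC(C)(C)OC(=O)N[C@@H](Cc1ccc(cc1)Oc1cc(CCl)ccc1OCc1ccc(OC)cc1)C(=O)N(C)OC | intermediate (not isolated)
8 | (S)-benzylic p-tolyl sulfone Weinreb amide | CC(C)(C)OC(=O)N[C@@H](Cc1ccc(cc1)Oc1cc(CS(=O)(=O)c2ccc(C)cc2)ccc1OCc1ccc(OC)cc1)C(=O)N(C)OC | intermediate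
9 | (S)-N-Boc α-amino aldehyde | CC(C)(C)OC(=O)N[C@@H](Cc1ccc(cc1)Oc1cc(CS(=O)(=O)c2ccc(C)cc2)ccc1OCc1ccc(OC)cc1)C=O | intermediate
10 | aminoacetaldehyde dimethyl acetal | NCC(OC)OC | starting material
11 | (S)-secondary amine (N4-Boc, N1–H, N1–CH2CH(OCH3)2) | CC(C)(C)OC(=O)N[C@@H](Cc1ccc(cc1)Oc1cc(CS(=O)(=O)c2ccc(C)cc2)ccc1OCc1ccc(OC)cc1)CNCC(OC)OC | intermediate (not isolated)
12 | (S)-cascade precursor (N4-Boc, N1-Cbz, acetal, PMB ether, sulfone) | CC(C)(C)OC(=O)N[C@@H](Cc1ccc(cc1)Oc1cc(CS(=O)(=O)c2ccc(C)cc2)ccc1OCc1ccc(OC)cc1)CN(CC(OC)OC)C(=O)OCc1ccccc1 | intermediate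
13 | benzyl (5S)-5-{4-[2-hydroxy-5-(tosylmethyl)phenoxy]benzyl}-5,6-dihydropyrazine-1(2H)-carboxylate (cyclic imine C3=N4) | O=C(OCc1ccccc1)N1CC=N[C@@H](Cc2ccc(cc2)Oc2cc(CS(=O)(=O)c3ccc(C)cc3)ccc2O)C1 | intermediate (not isolated)
14 | (5S)-enamine tautomer (C2=C3, N4–H) carrying the ring A para-quinone methide (2-aryloxy-4-methylenecyclohexa-2,5-dien-1-one) | O=C(OCc1ccccc1)N1C=CN[C@@H](Cc2ccc(cc2)OC2=CC(=C)C=CC2=O)C1 | intermediate (not isolated)
15 | (2S,5S)-macrocyclic imine (C3=N4), N1-Cbz, ring A phenol | Oc1ccc2cc1Oc1ccc(cc1)C[C@H]1CN(C(=O)OCc3ccccc3)[C@H](C=N1)C2 | intermediate (not isolated)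
16 | (2S,5S)-N1-Cbz macrocyclic piperazine, N4–H, ring A phenol | Oc1ccc2cc1Oc1ccc(cc1)C[C@H]1CN(C(=O)OCc3ccccc3)[C@H](CN1)C2 | intermediate
17 | (2S,5S)-N1,N4-bis-Cbz macrocyclic piperazine, ring A phenol | Oc1ccc2cc1Oc1ccc(cc1)C[C@H]1CN(C(=O)OCc3ccccc3)[C@H](CN1C(=O)OCc1ccccc1)C2 | intermediate
18 | (2S,5S)-bis-Cbz salicyl alcohol (CH2OH ortho to the ring A hydroxyl) | OCc1cc2cc(c1O)Oc1ccc(cc1)C[C@H]1CN(C(=O)OCc3ccccc3)[C@H](CN1C(=O)OCc1ccccc1)C2 | intermediate (not isolated)
19 | (2S,5S)-bis-Cbz salicylaldehyde | O=Cc1cc2cc(c1O)Oc1ccc(cc1)C[C@H]1CN(C(=O)OCc3ccccc3)[C@H](CN1C(=O)OCc1ccccc1)C2 | intermediate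
20 | 2,5,6-triaminopyrimidin-4(3H)-one sulfate | Nc1nc(N)c(N)c(=O)[nH]1.OS(=O)(=O)O | starting material
21 | Schiff base of 19 at the 5-amino group of the triaminopyrimidinone | Nc1nc(N)c(N=Cc2cc3cc(c2O)Oc2ccc(cc2)C[C@H]2CN(C(=O)OCc4ccccc4)[C@H](CN2C(=O)OCc2ccccc2)C3)c(=O)[nH]1 | intermediate (not isolated)
22 | N1,N4-bis-Cbz guanipiperazine A | Nc1nc2nc(-c3cc4cc(c3O)Oc3ccc(cc3)C[C@H]3CN(C(=O)OCc5ccccc5)[C@H](CN3C(=O)OCc3ccccc3)C4)[nH]c2c(=O)[nH]1 | intermediate
23 | guanipiperazine A | Nc1nc2nc(-c3cc4cc(c3O)Oc3ccc(cc3)C[C@H]3CN[C@H](CN3)C4)[nH]c2c(=O)[nH]1 | target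

**Step count and risks**
Total steps: 12. Longest linear sequence: 11 steps (1 → 2 → 5 → 6 → 8 → 9 → 12 → 16 → 17 → 19 → 22 → 23; the branch from 3 through 4 is equally long).

Steps most likely to fail:

1. Step 8 (proposed new method). The transient quinone methide may oligomerise through intermolecular phenoxide C- or O-attack, or the cyclic imine may self-condense, faster than the enamine carbon closes the strained 14-membered ring. The fallback keeps the same ring-closing bond and the same quinone methide but uses a 1,3-dicarbonyl carbanion, a well-precedented partner for quinone methides. It sets out from aldehyde 9. Reductive amination with diethyl aminomalonate hydrochloride (NaBH(OAc)3) and N-acylation with CbzCl would give the N-Cbz aminomalonate F1. TFA with pentamethylbenzene would remove Boc and PMB, and on neutralisation N4 would close on one ester to the 3-oxopiperazine-2-carboxylate F2. Cs2CO3 in dilute MeCN would release the quinone methide, which the malonamate carbanion at C2 captures by 1,6-addition to give the macrocyclic lactam ester F3. Saponification with LiOH and thermal decarboxylation would give the macrocyclic lactam F4, in which the bridge forces C2–H cis. Reduction of the lactam with BH3·THF comes back to the route at 16.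

2. Step 3. Transmetalation and C–O coupling of the ortho-substituted, electron-poor phenol may be slow, so that protodeboronation and oxidation of the boronic acid to its phenol consume 4. The fallback is an Ullmann ether synthesis with the roles of the metal partners changed. It sets out from phenol 2 and purchased N-Boc-4-iodo-L-phenylalanine F5, which is converted as in step 2 to the iodo Weinreb amide F6. Coupling of F6 with 2 (CuI, N,N-dimethylglycine, Cs2CO3, dioxane, 90 °C) comes back to the route at 5.

3. Step 11. The condensation may stall at the hydrogen-bonded salicylaldimine, or the aerobic dehydrogenation of the dihydropurine may be incomplete or accompanied by oxidation of the phenol. The fallback is the non-oxidative acid variant of the Traube synthesis. It sets out from 19. Pinnick oxidation (NaClO2, NaH2PO4, 2-methyl-2-butene) would give the salicylic acid F7. Carbodiimide coupling with the 5-amino group of 2,5,6-triaminopyrimidin-4(3H)-one would give the amide F8. Cyclodehydration (hexamethyldisilazane, cat. (NH4)2SO4, reflux) comes back to the route at 22.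

**Further compounds**
F1 | step 8 | diethyl 2-{(benzyloxycarbonyl)[(S)-2-(Boc-amino)-3-aryl-propyl]amino}malonate (aryl as in 9) | CC(C)(C)OC(=O)N[C@@H](Cc1ccc(cc1)Oc1cc(CS(=O)(=O)c2ccc(C)cc2)ccc1OCc1ccc(OC)cc1)CN(C(C(=O)OCC)C(=O)OCC)C(=O)OCc1ccccc1
F2 | step 8 | ethyl (5S)-1-Cbz-5-{4-[2-hydroxy-5-(tosylmethyl)phenoxy]benzyl}-3-oxopiperazine-2-carboxylate (C2 epimers) | CCOC(=O)C1N(C(=O)OCc2ccccc2)C[C@H](Cc2ccc(cc2)Oc2cc(CS(=O)(=O)c3ccc(C)cc3)ccc2O)NC1=O
F3 | step 8 | macrocyclic lactam ester (C3=O, CO2Et on C2, bridge cis to the C5 arm) | Oc1ccc2cc1Oc1ccc(cc1)C[C@H]1CN(C(=O)OCc3ccccc3)[C@](C(=O)OCC)(C(=O)N1)C2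
F4 | step 8 | macrocyclic lactam (C3=O, N1-Cbz, cis) | Oc1ccc2cc1Oc1ccc(cc1)C[C@H]1CN(C(=O)OCc3ccccc3)[C@H](C(=O)N1)C2
F5 | step 3 | N-Boc-4-iodo-L-phenylalanine (purchased) | CC(C)(C)OC(=O)N[C@@H](Cc1ccc(I)cc1)C(=O)O
F6 | step 3 | Weinreb amide of N-Boc-4-iodo-L-phenylalanine | CC(C)(C)OC(=O)N[C@@H](Cc1ccc(I)cc1)C(=O)N(C)OC
F7 | step 11 | bis-Cbz salicylic acid (CO2H in place of CHO of 19) | OC(=O)c1cc2cc(c1O)Oc1ccc(cc1)C[C@H]1CN(C(=O)OCc3ccccc3)[C@H](CN1C(=O)OCc1ccccc1)C2
F8 | step 11 | 5-aroylamino-2,6-diaminopyrimidin-4(3H)-one from F7 | Nc1nc(N)c(NC(=O)c2cc3cc(c2O)Oc2ccc(cc2)C[C@H]2CN(C(=O)OCc4ccccc4)[C@H](CN2C(=O)OCc2ccccc2)C3)c(=O)[nH]1
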